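**Assumptions:** ethyl (E)-3-bromobut-2-enoate is taken as a catalogue reagent. Locants follow labdane numbering (C19 = axial carbon on C4, C20 = methyl on C10, C17 = exocyclic methylene carbon). The target SMILES is the ent-labdane series with 2-OH, C19 and C20 on the same face.

**Retrosynthetic overview**
- Rings A and B, the stereocentres C4, C5, C9 and C10, the 8(17)-methylene and an oxidised C19 are bought together in andrographolide, which has the target's absolute configuration; no carbocycle is built.
- C12–C13: the butenolide is cut off at the 12,13-alkene, and the (E)-3-methyl-2-enoate chain is attached by a visible-light nickel/photoredox coupling of a C12 iodide with an (E)-β-bromocrotonate that carries the alkene geometry.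
- C2–O: the 3-OH is moved to C2 through the C19 acid: 19,3-β-lactone (first ring formed), then dyotropic hydride-shift ring expansion to the 19,2-γ-lactone (second ring formed); the tether fixes the axial C2 configuration.
- Saponification of lactone and ester releases the hydroxy diacid.

**Step 1**
Reactants: 1 andrographolide
Product: 2 (3R,4R,5S,9R,10S)-3,19-dihydroxy-13,14,15,16-tetranorlabd-8(17)-en-12-al
Conditions: KMnO4 (1.5 equiv, in portions), MgSO4, THF/H2O 4:1, −15 °C, 30 min; filter through Celite
Reagents that add atoms: potassium permanganate, [K+].[O-][Mn](=O)(=O)=O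
Why: Permanganate oxidative alkene cleavage (cis-dihydroxylation then glycol fission, Lemieux–von Rudloff type) is expected to take the conjugated, electron-poor 12,13-alkene of the alkylidene lactone faster than the hindered 8(17)-methylene flanked by C9 and quaternary C10, as in classical labdane side-chain degradations; the butenolide carbons leave as a keto lactone and no stereocentre is touched.

**Step 2**
Reactants: 2 (3R,4R,5S,9R,10S)-3,19-dihydroxy-13,14,15,16-tetranorlabd-8(17)-en-12-al
Product: 3 (3R,4R,5S,9R,10S)-13,14,15,16-tetranorlabd-8(17)-ene-3,12,19-triol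
Conditions: NaBH4 (1.0 equiv), MeOH, 0 °C, 20 min
Reagents that add atoms: none
Why: Chemoselective borohydride reduction of the aldehyde; the alkene and all stereocentres are untouched.

**Step 3**
Reactants: 3 (3R,4R,5S,9R,10S)-13,14,15,16-tetranorlabd-8(17)-ene-3,12,19-triol
Product: 4 (3R,4R,5S,9R,10S)-12-iodo-13,14,15,16-tetranorlabd-8(17)-ene-3,19-diol
Conditions: PPh3 (1.15 equiv), I2 (1.1 equiv), imidazole (2.5 equiv), THF, 0 °C, 1 h
Reagents that add atoms: iodine, II
Why: Garegg–Samuelsson (Appel-type) iodination: the unhindered primary 12-OH forms the alkoxyphosphonium and is displaced by iodide (SN2) far faster than the neopentyl 19-OH next to quaternary C4 or the secondary 3-OH, so one equivalent of reagent is selective; no stereocentre is involved.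

**Step 4**
Reactants: 4 (3R,4R,5S,9R,10S)-12-iodo-13,14,15,16-tetranorlabd-8(17)-ene-3,19-diol; 5 ethyl (E)-3-bromobut-2-enoate
Product: 6 ethyl (3R,4R,5S,9R,10S,13E)-3,19-dihydroxylabda-8(17),13-dien-15-oate
Conditions: 5 (1.5 equiv), Ir[dF(CF3)ppy]2(dtbbpy)PF6 (1 mol%), NiCl2(dme) (5 mol%), 4,4'-di-tert-butyl-2,2'-bipyridine (5 mol%), (Me3Si)3SiH (1.2 equiv), Na2CO3 (2 equiv), DME, blue LEDs (450 nm), 25 °C
Reagents that add atoms: 5 ethyl (E)-3-bromobut-2-enoate, C/C(Br)=C\C(=O)OCC
Why: Nickel/photoredox cross-electrophile coupling: the photogenerated silyl radical abstracts iodine from 4, the primary C12 radical is captured by the vinylnickel species formed from 5, and reductive elimination forms C12–C13 with retention of the E geometry (methyl cis to the ester); the C12 radical has only a disfavoured 5-endo path to the 8(17)-alkene, free hydroxyls are tolerated, and no stereocentre is touched.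

**Step 5**
Reactants: 6 ethyl (3R,4R,5S,9R,10S,13E)-3,19-dihydroxylabda-8(17),13-dien-15-oate
Product: 8 (3R,4S,5S,9R,10S,13E)-15-ethoxy-3-hydroxy-15-oxolabda-8(17),13-dien-19-oic acid, via hydroxy aldehyde 7 (not isolated)
Conditions: TEMPO (0.2 equiv), PhI(OAc)2 (1.2 equiv), CH2Cl2, 23 °C, 3 h; then t-BuOH/H2O, 2-methyl-2-butene (20 equiv), NaH2PO4 (4 equiv), NaClO2 (3 equiv), 0 → 23 °C
Reagents that add atoms: sodium chlorite, [Na+].[O-]Cl=O
Why: TEMPO/PhI(OAc)2 oxidation (oxoammonium, strongly primary-selective, leaves the secondary 3-OH) followed in the same flask by Pinnick chlorite oxidation with 2-methyl-2-butene as hypochlorite scavenger so the alkenes survive; C3 stays an alcohol, which avoids a decarboxylation-prone β-keto acid, and C4 keeps its configuration (only its CIP label changes).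

**Step 6**
Reactants: 8 (3R,4S,5S,9R,10S,13E)-15-ethoxy-3-hydroxy-15-oxolabda-8(17),13-dien-19-oic acid
Product: 9 ethyl (3R,4S,5S,9R,10S,13E)-19-oxo-3,19-epoxylabda-8(17),13-dien-15-oate (cis-fused 19,3-β-lactone)
Conditions: PhSO2Cl (1.5 equiv), pyridine, 0 → 5 °C, 14 h
Reagents that add atoms: none
Why: Adam β-lactonisation by carboxyl activation (mixed sulfonic–carboxylic anhydride attacked by the 3-OH): the equatorial 3-OH and the axial C19 are cis-vicinal and the C3–O bond is never broken, so C3 is retained and the cis-fused four-membered lactone closes.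

**Step 7**
Reactants: 9 ethyl (3R,4S,5S,9R,10S,13E)-19-oxo-3,19-epoxylabda-8(17),13-dien-15-oate (cis-fused 19,3-β-lactone)
Product: 10 ethyl (2R,4R,5S,9R,10S,13E)-19-oxo-2,19-epoxylabda-8(17),13-dien-15-oate (bridged 19,2-γ-lactone)
Conditions: Zn(OTf)2 (1.0 equiv), 2,6-di-tert-butylpyridine (0.2 equiv), CH2Cl2, 23 °C (40 °C if slow)
Reagents that add atoms: none
Why: Proposed new method: a Lewis-acid-triggered dyotropic 1,2-oxygen transposition with hydride shift on a ring-A-fused β-lactone — zinc coordination to the lactone carbonyl weakens the C3–O bond, the cis-fused four-membered ring holds ring A boat-like (C2 and C5 at the prow positions) so that only the C2 hydrogen on the face opposite the lactone is antiperiplanar to C3–O, and that hydrogen migrates to C3 while the carboxylate oxygen closes on C2 from the lactone face, releasing about 20 kcal/mol of ring strain and setting the new C2–O bond cis to C19 (axial, 2R) purely through the tether; shifts from C4 are misaligned and would place charge next to the carboxyl carbon, and the hindered pyridine keeps adventitious acid from isomerising the methylene; the closest known reaction type is the MgBr2- or Zn(OTf)2-promoted dyotropic (Wagner–Meerwein) ring expansion of β-lactones to γ-butyrolactones, which has not been used to move an oxygen from C3 to C2 of a terpenoid ring A or to make a 1,3-bridged lactone by hydride shift.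

**Step 8**
Reactants: 10 ethyl (2R,4R,5S,9R,10S,13E)-19-oxo-2,19-epoxylabda-8(17),13-dien-15-oate (bridged 19,2-γ-lactone)
Product: 11 (2R,4R,5S,9R,10S,13E)-2-hydroxylabda-8(17),13-diene-15,19-dioic acid
Conditions: LiOH·H2O (8 equiv), THF/H2O 2:1, 45 °C; then 0.5 M HCl to pH 4 at 0 °C, EtOAc extraction, no heating
Reagents that add atoms: lithium hydroxide monohydrate, [Li+].[OH-].O
Why: Saponification of the ethyl ester and of the bridged γ-lactone by acyl–oxygen cleavage keeps the C2–O bond and its 2R configuration and leaves the β,β-disubstituted E-enoate geometry intact; cold acidification only to pH 4 avoids relactonisation of the 1,3-diaxial hydroxy acid.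

**Compound list**
1 | andrographolide | C=C1CC[C@H]2[C@@](C)(CC[C@@H](O)[C@@]2(C)CO)[C@@H]1C/C=C3/C(=O)OC[C@H]3O | starting material
2 | (3R,4R,5S,9R,10S)-3,19-dihydroxy-13,14,15,16-tetranorlabd-8(17)-en-12-al | C=C1CC[C@H]2[C@@](C)(CC[C@@H](O)[C@@]2(C)CO)[C@@H]1CC=O | intermediate
3 | (3R,4R,5S,9R,10S)-13,14,15,16-tetranorlabd-8(17)-ene-3,12,19-triol | C=C1CC[C@H]2[C@@](C)(CC[C@@H](O)[C@@]2(C)CO)[C@@H]1CCO | intermediate
4 | (3R,4R,5S,9R,10S)-12-iodo-13,14,15,16-tetranorlabd-8(17)-ene-3,19-diol | C=C1CC[C@H]2[C@@](C)(CC[C@@H](O)[C@@]2(C)CO)[C@@H]1CCI | intermediate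
5 | ethyl (E)-3-bromobut-2-enoate | C/C(Br)=C\C(=O)OCC | starting material
6 | ethyl (3R,4R,5S,9R,10S,13E)-3,19-dihydroxylabda-8(17),13-dien-15-oate | C=C1CC[C@H]2[C@@](C)(CC[C@@H](O)[C@@]2(C)CO)[C@@H]1CC/C(C)=C/C(=O)OCC | intermediate
7 | ethyl (3R,4S,5S,9R,10S,13E)-3-hydroxy-19-oxolabda-8(17),13-dien-15-oate (hydroxy aldehyde) | C=C1CC[C@H]2[C@@](C)(CC[C@@H](O)[C@@]2(C)C=O)[C@@H]1CC/C(C)=C/C(=O)OCC | intermediate (not isolated)
8 | (3R,4S,5S,9R,10S,13E)-15-ethoxy-3-hydroxy-15-oxolabda-8(17),13-dien-19-oic acid | C=C1CC[C@H]2[C@@](C)(CC[C@@H](O)[C@@]2(C)C(=O)O)[C@@H]1CC/C(C)=C/C(=O)OCC | intermediate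
9 | ethyl (3R,4S,5S,9R,10S,13E)-19-oxo-3,19-epoxylabda-8(17),13-dien-15-oate (cis-fused 19,3-β-lactone) | C=C1CC[C@H]2[C@@](C)(CC[C@H]3OC(=O)[C@@]23C)[C@@H]1CC/C(C)=C/C(=O)OCC | intermediate
10 | ethyl (2R,4R,5S,9R,10S,13E)-19-oxo-2,19-epoxylabda-8(17),13-dien-15-oate (bridged 19,2-γ-lactone) | C=C1CC[C@H]2[C@@](C)(C[C@@H]3C[C@@]2(C)C(=O)O3)[C@@H]1CC/C(C)=C/C(=O)OCC | intermediate
11 | (2R,4R,5S,9R,10S,13E)-2-hydroxylabda-8(17),13-diene-15,19-dioic acid | C=C1CC[C@H]2[C@@](C)(C[C@@H](O)C[C@@]2(C)C(=O)O)[C@@H]1CC/C(C)=C/C(=O)O | target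

**Totals**
Total step count: 8 (step 5 is a two-stage, one-flask operation).
Longest linear sequence: 8 steps (1 → 11).

**Three steps most likely to fail**

Step 1 (selectivity between the 12,13-alkene and the 8(17)-methylene; over-oxidation of the aldehyde). The fallback sets out from 1 and comes back at 2. It replaces the ambiphilic oxidant by a purely nucleophilic one: t-BuOOH/DBU in THF (Weitz–Scheffer epoxidation) can attack only the Michael-acceptor alkene and gives 12,13-epoxyandrographolide F1. H5IO6 in THF/H2O at 0 °C then opens and cleaves the epoxide to aldehyde 2.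

Step 4 (hydrodehalogenation of 4 or 5, erosion of the E geometry, interference by the free diol). The fallback sets out from 4 and comes back at 6. It uses a polar organometallic coupling instead of the radical one: TESCl/imidazole gives the bis(triethylsilyl) ether of the iodide F2. Activated zinc dust with LiCl in THF at 40 °C inserts to give the alkylzinc iodide F3. Stereoretentive Negishi coupling with 5 under Pd(PPh3)4 gives the bis(triethylsilyl) enoate F4. AcOH/THF/H2O removes both silyl groups to give 6.

Step 7 (the proposed new step; competing decarboxylation to a 19-nor alkene, ring contraction by C1 shift, or acid isomerisation of the methylene). The fallback uses known chemistry, sets out from 7 (step 5 is stopped after the TEMPO stage and 7 is isolated) and comes back at 10. Burgess reagent in benzene at 50 °C (syn elimination; only C2 carries a β-hydrogen, and the C4 acyl group disfavours cationic rearrangement) gives the 2-ene aldehyde F5. Pinnick oxidation gives the 2-ene acid F6. Iodolactonisation (I2, NaHCO3, MeCN, 0 °C, dark) delivers the carboxylate to C2 from the C19 face with iodine anti on C3, giving the iodolactone F7. Bu3SnH/AIBN in benzene at 80 °C removes the iodine to give 10.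

**Further compounds**
F1 | step 1 | 12,13-epoxyandrographolide (epoxide diastereomers) | C=C1CC[C@H]2[C@@](C)(CC[C@@H](O)[C@@]2(C)CO)[C@@H]1CC3OC34C(=O)OC[C@H]4O
F2 | step 4 | (3R,4R,5S,9R,10S)-12-iodo-3,19-bis(triethylsilyloxy)-13,14,15,16-tetranorlabd-8(17)-ene | C=C1CC[C@H]2[C@@](C)(CC[C@@H](O[Si](CC)(CC)CC)[C@@]2(C)CO[Si](CC)(CC)CC)[C@@H]1CCI
F3 | step 4 | alkylzinc iodide of F2 (C12–Zn–I) | C=C1CC[C@H]2[C@@](C)(CC[C@@H](O[Si](CC)(CC)CC)[C@@]2(C)CO[Si](CC)(CC)CC)[C@@H]1CC[Zn]I
F4 | step 4 | ethyl (3R,4R,5S,9R,10S,13E)-3,19-bis(triethylsilyloxy)labda-8(17),13-dien-15-oate | C=C1CC[C@H]2[C@@](C)(CC[C@@H](O[Si](CC)(CC)CC)[C@@]2(C)CO[Si](CC)(CC)CC)[C@@H]1CC/C(C)=C/C(=O)OCC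
F5 | step 7 | ethyl (4R,5S,9R,10S,13E)-19-oxolabda-2,8(17),13-trien-15-oate | C=C1CC[C@H]2[C@@](C)(CC=C[C@@]2(C)C=O)[C@@H]1CC/C(C)=C/C(=O)OCC
F6 | step 7 | (4R,5S,9R,10S,13E)-15-ethoxy-15-oxolabda-2,8(17),13-trien-19-oic acid | C=C1CC[C@H]2[C@@](C)(CC=C[C@@]2(C)C(=O)O)[C@@H]1CC/C(C)=C/C(=O)OCC
F7 | step 7 | ethyl (2R,3R,4R,5S,9R,10S,13E)-3-iodo-19-oxo-2,19-epoxylabda-8(17),13-dien-15-oate | C=C1CC[C@H]2[C@@](C)(C[C@@H]3[C@H](I)[C@@]2(C)C(=O)O3)[C@@H]1CC/C(C)=C/C(=O)OCC
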